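## The problem

The target 31 is a 3,6-dihydro-1,2-dioxine in which O1 and O2 bridge C6 and C3 and C4=C5 is the ring alkene with ethyl on C4. C3 carries H and the CH2CO2H arm (C2, C1). C6 carries ethyl, O1 and the chain C7–C14, which has a methyl-bearing carbon C8 and a carbon C10 bearing ethyl and butyl (C11–C14). The configuration is 3R,6R,8S,10S, which puts the acetic acid arm and the C6 ethyl group on the same face of the ring.

C8 and C10 are 1,3-related tertiary carbons with no heteroatom nearby, and C10 is stereogenic only because ethyl differs from butyl. No reagent can be trusted to tell these arms apart by size, so they must enter by chemically different operations and C10 must be set against C8 in a rigid frame.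

C6 is a tertiary peroxy carbon whose two alkyl arms (ethyl and C7H2) are sterically alike, and it lies on a flexible chain three bonds from C8. It therefore needs reagent control and a stereospecific C–O bond formation. For the same reason C6 cannot steer C3 across the ring, so C3 needs independent control.

The O–O bond will not tolerate organolithium or Grignard reagents, low-valent metals, phosphines or hydrogenation. C3–H, flanked by the peroxide and the carboxymethyl group, invites base-induced ring opening. The peroxide should therefore enter after all organometallic C–C bond formations, and the acid should be unveiled last.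

The feature that makes the key step possible is the six-carbon string C6–C7–C8–C9–C10–CH2(ethyl), which needs oxygen only at C6. Folded into a ring it is a 3,5-disubstituted cyclohexanone (ring C1 = C6, C6 = C7, C5 = C8, C4 = C9, C3 = C10, C2 = the ethyl CH2). The 1,3-relation of C8 and C10 becomes a trans-3,5 relation across the ring, and butyl and ethyl are distinguished by ring position.

## Retrosynthesis

**C1 oxidation level.** Acid 31 is traced through aldehyde 30 to the 3-allyl dioxine 29; the only bond cut is the terminal C=C of the allyl group. A carboxyl or ester at C1 during ring closure would put the C3 leaving group β to a carbonyl and cause elimination to a dienoate, whereas an allyl group is inert and arrives together with the C3 stereocentre. The forward reaction must cleave a monosubstituted alkene beside a hindered ring alkene and an O–O bond.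

**C3–O2 bond.** Dioxine 29 is opened to the allylic mesylate 28, made from alcohol 27. The forward step is a 6-exo-tet displacement at C3 by the C6 peroxide anion with inversion. Closing the same bond by conjugate addition would leave C3 to be directed by C6, which cannot discriminate. Closing at C6 instead would require substitution at a tertiary centre. The precursor is acyclic with C3 as a carbinol. The step demands clean inversion at an allylic secondary sulfonate and a Z alkene that holds C3 and C6 together.

**C2–C3 bond.** Alcohol 27 is cut to the Z-enal 26 and an allyl nucleophile. Asymmetric allylboration sets C3 under reagent control, which is needed because C6 is remote and undiscriminating. An acetate aldol would bring C1 in at the wrong oxidation level for the closure.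

**C4=C5 bond.** Enal 26 goes back through alcohol 25 and ester 24 to aldehyde 21 and phosphonate 23, which is made from 22. A Z-selective Horner–Wadsworth–Emmons reaction of a diaryl phosphonate brings in C3, C4 and the C4 ethyl group. Aldehyde 21 has no α-hydrogen and cannot epimerise. An olefination with a branched non-stabilised ylide would give neither the yield nor the geometry.

**C6–O1 bond.** Aldehyde 21 comes from diol 20 and this from hydroperoxide 19, which is the product of opening epoxy alcohol 18 at its tertiary carbon with inversion. This is the only stereospecific entry to a tertiary hydroperoxide, and the epoxide is available under reagent control. One carbon is sacrificed in the later glycol cleavage.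

**C6–ethyl and C5–C6 bonds.** Epoxy alcohol 18 comes from the E-allylic alcohol 17, whose alkene geometry encodes C6. Alcohol 17 is traced through ester 16 to the Z-enol triflate 15 (cut: C6–ethyl, iron-catalysed coupling with retention) and the β-keto ester 14 (cut: C5–C6, two-carbon homologation of acid 11). Olefination of an ethyl ketone would give both geometries because the two arms are alike, whereas chelation fixes the triflate geometry by construction.

**Ring cleavage.** Acid 11 is traced through the vinyl acid 10 and the aldehyde acid 9 to the silyl enol ether 8 by reconnecting C6 with the ethyl CH2. Forward, ozonolysis cuts ring bond C1=C2, and the aldehyde on C10 becomes ethyl by methylenation and hydrogenation. The precursor 8 has one ring and both chain stereocentres.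

**C10–C11 bond (key step).** Enol ether 8 is cut at the ring C3–butyl bond to enone 4, cuprate 7 (from 5) and silyl chloride 6. The ring methyl group controls the new centre, and silylation fixes the enolate toward C2, which later decides where the ring opens.

**Enone.** Enone 4 is assembled from 1 and 2 by an organocatalytic Michael–aldol–decarboxylation sequence. A route by conjugate methyl addition to a cyclohexenone would have to desaturate a saturated ketone away from its methyl-bearing side, where the two α-methylene groups differ too little. The annulation places the double bond unambiguously. Any minor enantiomer of 4 becomes a separable diastereomer series after the reagent-controlled epoxidation to 18.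

## Roads not taken

**Alternative 1:** The cut is C3–O2, made forward by base-mediated conjugate addition of the C6 hydroperoxide in the dienoate methyl (2E,4Z,6R,8S,10S)-4,6,10-triethyl-6-hydroperoxy-8-methyltetradeca-2,4-dienoate A1 to give the methyl ester A2 of the target.
- Merits: C1 is at the ester level throughout, the base is mild, and there is no leaving group at the allylic C3.
- Weak points: the new centre C3 would have to be directed by C6, whose ethyl and C7H2 arms are nearly equal, and the ring oxygens carry no substituents that could amplify the difference. The addition is reversible and the 4Z geometry of A1 can be lost under base.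
- Comparison: from enal 26 this closure is one step shorter and avoids both the allylic sulfonate and the β-peroxy aldehyde. The chosen plan offers instead a C3 fixed by reagent control and inversion. This road is kept as the fallback for step 19. As a strategy it does not address C8 and C10.

**Alternative 2:** The cut is C6–O1, made forward by molybdenum-heteropolyacid-catalysed perhydrolysis of the epoxy alcohol A3 (identical with 18) to the hydroperoxy diol A4 (identical with 19).
- Merits: it is stereospecific at a tertiary carbon and rests on reagent-controlled epoxidation.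
- Comparison: for C6 this road is equal to the chosen plan, because the chosen route uses exactly this step (steps 10 and 11) and also closes at C3 by displacement.
- Weak points: as an organising idea it leaves the harder chain problem open, namely C10 with its ethyl and butyl arms and its relation to C8. It also carries a sacrificial carbon and a free hydroperoxide next to a diol.
- The chosen plan adds a defined origin for each arm at C10.

**Alternative 3:** The cut is the four C–H bonds at C7–C10, made forward by iridium P,N-catalysed hydrogenation of a dienol such as (2E,4E)-5-ethyl-3-methylnona-2,4-dien-1-ol A5 to (3S,5S)-5-ethyl-3-methylnonan-1-ol A6.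
- Merits: one catalytic step sets both chain centres, and the route to the C6–C14 fragment is at least as short as steps 1 to 5 here. In step count and atom economy it is the better road.
- Weak points: the configuration at C10 is encoded only in the geometry of a trisubstituted alkene whose two arms are ethyl and butyl, so A5 must be geometrically pure at that bond. The conjugated diene can isomerise or be reduced 1,4 before the second addition. Two independent face selections must both succeed, and one of them under the influence of the first new centre.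
- The chosen plan offers instead a relative configuration fixed by ring geometry and arms distinguished by origin rather than by catalyst recognition.

Key step: step 2

Assumption: the diarylprolinol silyl ether in step 1 is taken to follow the usual shielding model, so that the (R)-catalyst gives (S)-4; if the sense proves opposite, the (S)-catalyst is used and nothing else changes.

## Steps

Step 1
Reactants: 1 (E)-but-2-enal; 2 tert-butyl 3-oxobutanoate
Product: 4 (5S)-5-methylcyclohex-2-en-1-one, via Michael adduct 3 (not isolated)
Conditions: (R)-2-[bis(3,5-bis(trifluoromethyl)phenyl)(trimethylsilyloxy)methyl]pyrrolidine (10 mol %), toluene, rt; then TsOH·H2O (20 mol %), toluene, 80 °C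
Reagents that add atoms: none
Why: Iminium-catalysed Michael addition of the β-keto ester to the Si face of C3 of the enal (the face left open by the aryl carbinol arm) sets the methyl-bearing centre; acid then drives intramolecular aldol condensation, loss of isobutene and decarboxylation (organocatalytic Robinson-type annulation). The double bond can only form on the side remote from the methyl group.

Step 2
Reactants: 4 (5S)-5-methylcyclohex-2-en-1-one; 5 butyllithium; 6 chlorotrimethylsilane
Product: 8 {[(3S,5S)-3-butyl-5-methylcyclohex-1-en-1-yl]oxy}(trimethyl)silane, via lithium dibutylcuprate 7 (not isolated)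
Conditions: BuLi (2.4 equiv), CuI (1.2 equiv), THF, −40 °C; then Me3SiCl (2.5 equiv) and 4, −78 °C; Et3N, pentane, cold aq. NaHCO3
Reagents that add atoms: none
Why: This is a Me3SiCl-accelerated conjugate addition of a lithium dialkylcuprate to a cyclohexenone; the closest known reaction type is the trans-selective cuprate addition to 5-substituted cyclohex-2-enones with in situ O-silylation. The cuprate forms a π-complex with C2=C3, Me3SiCl silylates the carbonyl oxygen of this complex, and reductive elimination forms the C3–butyl bond (C10–C11 of 31). No ring is closed. The new stereocentre C3 is controlled by the ring methyl group at C5: in the half-chair with this methyl pseudo-equatorial, butyl enters along the axial trajectory that leads to a chair-like enol ether, which is the face anti to the methyl group, so the trans-3,5 product results and 10S follows from 8S. The step needs facial selectivity, secured by the C5 methyl group, and a regiodefined enol ether, secured because the C1=C2 silyl enol ether is the direct product of addition and cannot equilibrate at −78 °C. Butyl and the future ethyl arm are thereby told apart by origin, butyl as the nucleophile and ethyl from ring carbon C2. The Et3N quench and cold bicarbonate work-up keep the acid-labile enol ether intact.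

Step 3
Reactants: 8 {[(3S,5S)-3-butyl-5-methylcyclohex-1-en-1-yl]oxy}(trimethyl)silane
Product: 9 (3S,5S)-5-formyl-3-methylnonanoic acid
Conditions: O3, CH2Cl2/MeOH (4:1), −78 °C; Me2S, −78 °C to rt
Reagents that add atoms: ozone, [O-][O+]=O
Why: Ozonolysis of a silyl enol ether cleaves the electron-rich C1=C2 bond; after reduction C2 appears as the aldehyde on the butyl-bearing carbon and C1 as a silyl ester that methanol converts into the acid. No stereocentre is touched, and the α-branched aldehyde is used without chromatography.

Step 4
Reactants: 9 (3S,5S)-5-formyl-3-methylnonanoic acid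
Product: 10 (3S,5S)-5-ethenyl-3-methylnonanoic acid
Conditions: Ph3PCH3Br (2.5 equiv), KN(SiMe3)2 (2.4 equiv), THF, 0 °C; then 9, −78 to 0 °C; aq. HCl
Reagents that add atoms: methyltriphenylphosphonium bromide, C[P+](c1ccccc1)(c1ccccc1)c1ccccc1.[Br-]
Why: Wittig methylenation; the first equivalent of ylide converts the acid into an inert carboxylate, and the non-stabilised ylide adds to the aldehyde at low temperature faster than it enolises it, so C5 should not epimerise.

Step 5
Reactants: 10 (3S,5S)-5-ethenyl-3-methylnonanoic acid
Product: 11 (3S,5S)-5-ethyl-3-methylnonanoic acid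
Conditions: H2 (1 atm), Pd/C (5 mol %), EtOAc, rt
Reagents that add atoms: none
Why: Heterogeneous hydrogenation of a monosubstituted alkene completes the ethyl arm at C10; no other reducible group is present.

Step 6
Reactants: 11 (3S,5S)-5-ethyl-3-methylnonanoic acid; 12 potassium 3-ethoxy-3-oxopropanoate
Product: 14 ethyl (5S,7S)-7-ethyl-5-methyl-3-oxoundecanoate, via acyl imidazole 13 (not isolated)
Conditions: CDI, THF, rt; then 12, MgCl2, Et3N, MeCN, rt to 40 °C; aq. HCl
Reagents that add atoms: 1,1'-carbonyldiimidazole, O=C(n1ccnc1)n1ccnc1 (its imidazolyl group is carried in 13 only)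
Why: Masamune-type homologation: the acyl imidazole acylates the magnesium enolate of the malonate half-ester, and decarboxylation gives the β-keto ester, forming the C5–C6 bond of 31.

Step 7
Reactants: 14 ethyl (5S,7S)-7-ethyl-5-methyl-3-oxoundecanoate
Product: 15 ethyl (2Z,5S,7S)-7-ethyl-5-methyl-3-(trifluoromethanesulfonyloxy)undec-2-enoate
Conditions: Tf2O, saturated aq. LiOH, hexane, 5 °C
Reagents that add atoms: trifluoromethanesulfonic anhydride, O=S(=O)(OS(=O)(=O)C(F)(F)F)C(F)(F)F
Why: O-Triflation of the lithium-chelated enolate under two-phase Schotten–Baumann-type conditions; chelation holds the enolate oxygen cis to the ester, so the Z-enol triflate should form.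

Step 8
Reactants: 15 ethyl (2Z,5S,7S)-7-ethyl-5-methyl-3-(trifluoromethanesulfonyloxy)undec-2-enoate
Product: 16 ethyl (2E,5S,7S)-3,7-diethyl-5-methylundec-2-enoate
Conditions: EtMgBr (1.3 equiv), Fe(acac)3 (5 mol %), THF/NMP, −30 °C
Reagents that add atoms: ethylmagnesium bromide, CC[Mg]Br
Why: Iron-catalysed cross-coupling of an enol triflate with an alkyl Grignard reagent proceeds with retention of alkene geometry and is faster at −30 °C than addition to the ester; ethyl ends up cis to the ester, which fixes the geometry that later encodes C6.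

Step 9
Reactants: 16 ethyl (2E,5S,7S)-3,7-diethyl-5-methylundec-2-enoate
Product: 17 (2E,5S,7S)-3,7-diethyl-5-methylundec-2-en-1-ol
Conditions: i-Bu2AlH (2.2 equiv), CH2Cl2, −78 °C; aq. potassium sodium tartrate
Reagents that add atoms: none
Why: 1,2-Reduction of an α,β-unsaturated ester to the allylic alcohol by i-Bu2AlH; the alkene geometry is not affected.

Step 10
Reactants: 17 (2E,5S,7S)-3,7-diethyl-5-methylundec-2-en-1-ol
Product: 18 [(2S,3S)-3-ethyl-3-[(2S,4S)-4-ethyl-2-methyloctyl]oxiran-2-yl]methanol
Conditions: Ti(OiPr)4 (10 mol %), L-(+)-diethyl tartrate (12 mol %), t-BuOOH, 4 Å molecular sieves, CH2Cl2, −20 °C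
Reagents that add atoms: tert-butyl hydroperoxide, CC(C)(C)OO
Why: Sharpless asymmetric epoxidation of an E-trisubstituted allylic alcohol; with the L-(+)-tartrate oxygen is delivered to the face that gives the (2S,3S)-epoxide, as for geraniol, under reagent control independent of the remote chain centres.

Step 11
Reactants: 18 [(2S,3S)-3-ethyl-3-[(2S,4S)-4-ethyl-2-methyloctyl]oxiran-2-yl]methanol
Product: 19 (2S,3R,5S,7S)-3,7-diethyl-3-hydroperoxy-5-methylundecane-1,2-diol
Conditions: H2O2 (anhydrous, in Et2O), H3PMo12O40 (3 mol %), Et2O, 0 °C to rt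
Reagents that add atoms: hydrogen peroxide, OO
Why: Molybdenum-heteropolyacid-catalysed perhydrolysis of an epoxide: H2O2 opens the activated oxirane at the tertiary carbon, which bears the positive charge best and is remote from the hydroxymethyl group, with inversion, setting 6R of 31.

Step 12
Reactants: 19 (2S,3R,5S,7S)-3,7-diethyl-3-hydroperoxy-5-methylundecane-1,2-diol
Product: 20 (2S,3R,5S,7S)-3-[(tert-butyldimethylsilyl)peroxy]-3,7-diethyl-5-methylundecane-1,2-diol
Conditions: t-BuMe2SiCl (1.05 equiv), Et3N (1.2 equiv), CH2Cl2, −20 to 0 °C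
Reagents that add atoms: tert-butyl(chloro)dimethylsilane, CC(C)(C)[Si](C)(C)Cl
Why: Chemoselective O-silylation: the hydroperoxide is about three pKa units more acidic than the alcohols and its ammonium peroxide ion pair is an α-effect nucleophile, whereas alcohols react only slowly with the silyl chloride without a nucleophilic catalyst.

Step 13
Reactants: 20 (2S,3R,5S,7S)-3-[(tert-butyldimethylsilyl)peroxy]-3,7-diethyl-5-methylundecane-1,2-diol
Product: 21 (2R,4S,6S)-2-[(tert-butyldimethylsilyl)peroxy]-2,6-diethyl-4-methyldecanal
Conditions: NaIO4, THF/aq. NaH2PO4–Na2HPO4 buffer (pH 7), 0 °C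
Reagents that add atoms: none
Why: Periodate glycol cleavage removes the sacrificial carbon under neutral conditions that leave the silyl peroxide intact; the aldehyde has no α-hydrogen and cannot epimerise.

Step 14
Reactants: 22 ethyl 2-[bis(2-methylphenoxy)phosphoryl]acetate
Product: 23 ethyl 2-[bis(2-methylphenoxy)phosphoryl]butanoate
Conditions: NaH, DMSO/THF, rt; EtI
Reagents that add atoms: iodoethane, CCI
Why: C-Alkylation of the stabilised phosphonoacetate anion with a primary iodide; this carbon becomes C4 with its ethyl group.

Step 15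
Reactants: 21 (2R,4S,6S)-2-[(tert-butyldimethylsilyl)peroxy]-2,6-diethyl-4-methyldecanal; 23 ethyl 2-[bis(2-methylphenoxy)phosphoryl]butanoate
Product: 24 ethyl (2Z,4R,6S,8S)-4-[(tert-butyldimethylsilyl)peroxy]-2,4,8-triethyl-6-methyldodec-2-enoate
Conditions: NaH, THF, −78 to 0 °C
Reagents that add atoms: none
Why: Z-selective Horner–Wadsworth–Emmons olefination (Ando variant): the electron-poor diaryl phosphonate makes elimination from the kinetic adduct fast, and the bulky aldehyde reinforces the Z preference, so C6 and the ester carbon (C3 of 31) end up cis.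

Step 16
Reactants: 24 ethyl (2Z,4R,6S,8S)-4-[(tert-butyldimethylsilyl)peroxy]-2,4,8-triethyl-6-methyldodec-2-enoate
Product: 25 (2Z,4R,6S,8S)-4-[(tert-butyldimethylsilyl)peroxy]-2,4,8-triethyl-6-methyldodec-2-en-1-ol
Conditions: i-Bu2AlH (2.2 equiv), CH2Cl2, −78 °C; aq. potassium sodium tartrate
Reagents that add atoms: none
Why: Ester reduction by i-Bu2AlH at −78 °C; the peroxide, flanked by a quaternary carbon and a bulky silyl group, should be attacked much more slowly than the ester at this temperature, as in low-temperature hydride reductions of carbonyl groups next to hindered peroxides.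

Step 17
Reactants: 25 (2Z,4R,6S,8S)-4-[(tert-butyldimethylsilyl)peroxy]-2,4,8-triethyl-6-methyldodec-2-en-1-ol
Product: 26 (2Z,4R,6S,8S)-4-[(tert-butyldimethylsilyl)peroxy]-2,4,8-triethyl-6-methyldodec-2-enal
Conditions: MnO2 (activated, excess), CH2Cl2, rt, dark
Reagents that add atoms: none
Why: Heterogeneous allylic oxidation with MnO2 under neutral conditions; without acid or base the Z geometry should be kept, and the enal is used at once.

Step 18
Reactants: 26 (2Z,4R,6S,8S)-4-[(tert-butyldimethylsilyl)peroxy]-2,4,8-triethyl-6-methyldodec-2-enal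
Product: 27 (4S,5Z,7R,9S,11S)-7-[(tert-butyldimethylsilyl)peroxy]-5,7,11-triethyl-9-methylpentadeca-1,5-dien-4-ol
Conditions: (−)-Ipc2B(allyl), Et2O, −78 °C; then HOCH2CH2NH2
Reagents that add atoms: (−)-B-allyldiisopinocampheylborane, C=CCB([C@H]1[C@H](C)[C@H]2C[C@@H](C1)C2(C)C)[C@H]1[C@H](C)[C@H]2C[C@@H](C1)C2(C)C
Why: Brown allylboration through a chair transition state; the reagent from (+)-α-pinene adds allyl to the Si face of the aldehyde and gives the 4S carbinol under reagent control, the C7 centre being too remote to interfere. The non-oxidative amine work-up spares the silyl peroxide.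

Step 19
Reactants: 27 (4S,5Z,7R,9S,11S)-7-[(tert-butyldimethylsilyl)peroxy]-5,7,11-triethyl-9-methylpentadeca-1,5-dien-4-ol
Product: 29 (3R,6R)-4,6-diethyl-6-[(2S,4S)-4-ethyl-2-methyloctyl]-3-(prop-2-en-1-yl)-3,6-dihydro-1,2-dioxine, via allylic mesylate 28 (not isolated)
Conditions: Ms2O, i-Pr2NEt, THF, −40 °C; then Bu4NF, THF, −40 to 0 °C
Reagents that add atoms: methanesulfonic anhydride, CS(=O)(=O)OS(C)(=O)=O (its mesyl group is carried in 28 only)
Why: Fluoride removes the silyl group from the peroxide and the peroxide anion displaces the allylic mesylate in a 6-exo-tet SN2 reaction (intramolecular alkylation of a hydroperoxide by a secondary sulfonate) with inversion, converting 4S of 27 into 3R of the ring. The Z alkene holds the two ends together, and the chloride-free sulfonylation avoids an allylic chloride.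

Step 20
Reactants: 29 (3R,6R)-4,6-diethyl-6-[(2S,4S)-4-ethyl-2-methyloctyl]-3-(prop-2-en-1-yl)-3,6-dihydro-1,2-dioxine
Product: 30 [(3R,6R)-4,6-diethyl-6-[(2S,4S)-4-ethyl-2-methyloctyl]-3,6-dihydro-1,2-dioxin-3-yl]acetaldehyde
Conditions: OsO4 (2 mol %), NaIO4, 2,6-lutidine, dioxane/H2O, rt
Reagents that add atoms: osmium tetroxide (catalytic; its oxo ligands are renewed from water by NaIO4), O=[Os](=O)(=O)=O; water, O
Why: Lemieux–Johnson cleavage: OsO4 dihydroxylates the unhindered monosubstituted alkene much faster than the ring alkene, which is trisubstituted, flanked by the quaternary C6 and deactivated by two allylic C–O bonds; periodate cleaves the diol and leaves the O–O bond alone.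

Step 21
Reactants: 30 [(3R,6R)-4,6-diethyl-6-[(2S,4S)-4-ethyl-2-methyloctyl]-3,6-dihydro-1,2-dioxin-3-yl]acetaldehyde
Product: 31 [(3R,6R)-4,6-diethyl-6-[(2S,4S)-4-ethyl-2-methyloctyl]-3,6-dihydro-1,2-dioxin-3-yl]acetic acid
Conditions: NaClO2, NaH2PO4, 2-methylbut-2-ene, t-BuOH/H2O, 0 °C to rt
Reagents that add atoms: sodium chlorite, [Na+].[O-]Cl=O
Why: Pinnick oxidation in a weakly acidic buffer converts the aldehyde into the acid without base, so neither C3 nor the peroxide is endangered; the alkene scavenger removes hypochlorite.

## Compound list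

1 | (E)-but-2-enal | C/C=C/C=O | starting material
2 | tert-butyl 3-oxobutanoate | CC(=O)CC(=O)OC(C)(C)C | starting material
3 | tert-butyl (3S)-2-acetyl-3-methyl-5-oxopentanoate (both configurations at C2) | CC(=O)C(C(=O)OC(C)(C)C)[C@@H](C)CC=O | intermediate (not isolated)
4 | (5S)-5-methylcyclohex-2-en-1-one | O=C1C=CC[C@H](C)C1 | intermediate
5 | butyllithium | [Li]CCCC | starting material
6 | chlorotrimethylsilane | C[Si](C)(C)Cl | starting material
7 | lithium dibutylcuprate | [Li+].CCCC[Cu-]CCCC | intermediate (not isolated)
8 | {[(3S,5S)-3-butyl-5-methylcyclohex-1-en-1-yl]oxy}(trimethyl)silane | C[Si](C)(C)OC1=C[C@@H](CCCC)C[C@H](C)C1 | intermediate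
9 | (3S,5S)-5-formyl-3-methylnonanoic acid | CCCC[C@H](C=O)C[C@H](C)CC(=O)O | intermediate
10 | (3S,5S)-5-ethenyl-3-methylnonanoic acid | CCCC[C@H](C=C)C[C@H](C)CC(=O)O | intermediate
11 | (3S,5S)-5-ethyl-3-methylnonanoic acid | CCCC[C@H](CC)C[C@H](C)CC(=O)O | intermediate
12 | potassium 3-ethoxy-3-oxopropanoate | [K+].[O-]C(=O)CC(=O)OCC | starting material
13 | 1-[(3S,5S)-5-ethyl-3-methylnonanoyl]-1H-imidazole | CCCC[C@H](CC)C[C@H](C)CC(=O)n1ccnc1 | intermediate (not isolated)
14 | ethyl (5S,7S)-7-ethyl-5-methyl-3-oxoundecanoate | CCCC[C@H](CC)C[C@H](C)CC(=O)CC(=O)OCC | intermediate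
15 | ethyl (2Z,5S,7S)-7-ethyl-5-methyl-3-(trifluoromethanesulfonyloxy)undec-2-enoate | CCCC[C@H](CC)C[C@H](C)C/C(OS(=O)(=O)C(F)(F)F)=C/C(=O)OCC | intermediate
16 | ethyl (2E,5S,7S)-3,7-diethyl-5-methylundec-2-enoate | CCCC[C@H](CC)C[C@H](C)C/C(CC)=C/C(=O)OCC | intermediate
17 | (2E,5S,7S)-3,7-diethyl-5-methylundec-2-en-1-ol | CCCC[C@H](CC)C[C@H](C)C/C(CC)=C/CO | intermediate
18 | [(2S,3S)-3-ethyl-3-[(2S,4S)-4-ethyl-2-methyloctyl]oxiran-2-yl]methanol | CCCC[C@H](CC)C[C@H](C)C[C@]1(CC)O[C@H]1CO | intermediate
19 | (2S,3R,5S,7S)-3,7-diethyl-3-hydroperoxy-5-methylundecane-1,2-diol | CCCC[C@H](CC)C[C@H](C)C[C@](OO)(CC)[C@@H](O)CO | intermediate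
20 | (2S,3R,5S,7S)-3-[(tert-butyldimethylsilyl)peroxy]-3,7-diethyl-5-methylundecane-1,2-diol | CCCC[C@H](CC)C[C@H](C)C[C@](OO[Si](C)(C)C(C)(C)C)(CC)[C@@H](O)CO | intermediate
21 | (2R,4S,6S)-2-[(tert-butyldimethylsilyl)peroxy]-2,6-diethyl-4-methyldecanal | CCCC[C@H](CC)C[C@H](C)C[C@](OO[Si](C)(C)C(C)(C)C)(CC)C=O | intermediate
22 | ethyl 2-[bis(2-methylphenoxy)phosphoryl]acetate | CCOC(=O)CP(=O)(Oc1ccccc1C)Oc1ccccc1C | starting material
23 | ethyl 2-[bis(2-methylphenoxy)phosphoryl]butanoate (racemic) | CCOC(=O)C(CC)P(=O)(Oc1ccccc1C)Oc1ccccc1C | intermediate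
24 | ethyl (2Z,4R,6S,8S)-4-[(tert-butyldimethylsilyl)peroxy]-2,4,8-triethyl-6-methyldodec-2-enoate | CCCC[C@H](CC)C[C@H](C)C[C@](OO[Si](C)(C)C(C)(C)C)(CC)/C=C(CC)\C(=O)OCC | intermediate
25 | (2Z,4R,6S,8S)-4-[(tert-butyldimethylsilyl)peroxy]-2,4,8-triethyl-6-methyldodec-2-en-1-ol | CCCC[C@H](CC)C[C@H](C)C[C@](OO[Si](C)(C)C(C)(C)C)(CC)/C=C(CC)\CO | intermediate
26 | (2Z,4R,6S,8S)-4-[(tert-butyldimethylsilyl)peroxy]-2,4,8-triethyl-6-methyldodec-2-enal | CCCC[C@H](CC)C[C@H](C)C[C@](OO[Si](C)(C)C(C)(C)C)(CC)/C=C(CC)\C=O | intermediate
27 | (4S,5Z,7R,9S,11S)-7-[(tert-butyldimethylsilyl)peroxy]-5,7,11-triethyl-9-methylpentadeca-1,5-dien-4-ol | CCCC[C@H](CC)C[C@H](C)C[C@](OO[Si](C)(C)C(C)(C)C)(CC)/C=C(CC)\[C@@H](O)CC=C | intermediate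
28 | (4S,5Z,7R,9S,11S)-7-[(tert-butyldimethylsilyl)peroxy]-5,7,11-triethyl-9-methylpentadeca-1,5-dien-4-yl methanesulfonate | CCCC[C@H](CC)C[C@H](C)C[C@](OO[Si](C)(C)C(C)(C)C)(CC)/C=C(CC)\[C@@H](OS(C)(=O)=O)CC=C | intermediate (not isolated)
29 | (3R,6R)-4,6-diethyl-6-[(2S,4S)-4-ethyl-2-methyloctyl]-3-(prop-2-en-1-yl)-3,6-dihydro-1,2-dioxine | CCCC[C@H](CC)C[C@H](C)C[C@]1(CC)C=C(CC)[C@@H](CC=C)OO1 | intermediate
30 | [(3R,6R)-4,6-diethyl-6-[(2S,4S)-4-ethyl-2-methyloctyl]-3,6-dihydro-1,2-dioxin-3-yl]acetaldehyde | CCCC[C@H](CC)C[C@H](C)C[C@]1(CC)C=C(CC)[C@@H](CC=O)OO1 | intermediate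
31 | [(3R,6R)-4,6-diethyl-6-[(2S,4S)-4-ethyl-2-methyloctyl]-3,6-dihydro-1,2-dioxin-3-yl]acetic acid | CCCC[C@H](CC)C[C@H](C)C[C@]1(CC)C=C(CC)[C@@H](CC(=O)O)OO1 | target

## Step count and least certain steps

Total step count: 21. Longest linear sequence: 20 steps (steps 1–13 and 15–21); step 14 prepares phosphonate 23.

**Step 2 (key step).** The likeliest failure is erosion of facial selectivity. Silyl chloride acceleration makes the addition earlier and less discriminating, so some butyl may enter syn to the methyl group. Partial hydrolysis of the enol ether at work-up would also erase the regiochemical information. Fallback: starting from 4, the butyl group is added as BuMgBr under CuBr·SMe2 catalysis with a chiral ferrocenyl diphosphine chosen so that catalyst and ring methyl group favour the same face; the magnesium enolate is silylated in the same flask with Me3SiCl/Et3N, and the sequence returns at 8. The fallback makes no compound outside the list (F0).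

**Step 12.** The likeliest failure is competing silylation of the primary hydroxyl, or migration of the silyl group from the peroxide to the neighbouring C2 hydroxyl under base, because three hydroxylic sites lie close together. Fallback, from 18 and back at 20:
- The primary hydroxyl is first blocked with NaH and 4-methoxybenzyl chloride as (2S,3S)-2-ethyl-2-[(2S,4S)-4-ethyl-2-methyloctyl]-3-{[(4-methoxyphenyl)methoxy]methyl}oxirane F1.
- Perhydrolysis as in step 11 gives (2S,3R,5S,7S)-3,7-diethyl-3-hydroperoxy-1-[(4-methoxyphenyl)methoxy]-5-methylundecan-2-ol F2, in which the hydroperoxide is the only unhindered acidic site.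
- Silylation gives (2S,3R,5S,7S)-3-[(tert-butyldimethylsilyl)peroxy]-3,7-diethyl-1-[(4-methoxyphenyl)methoxy]-5-methylundecan-2-ol F3.
- DDQ in wet CH2Cl2 removes the benzyl ether and returns diol 20.

**Step 19.** The likeliest failure is ionisation of the doubly activated allylic mesylate before the peroxide anion arrives, with loss of configuration at C3 or allylic transposition, or E2 elimination toward C3 giving a diene. Fallback, from 26 and back at 31:
- Wittig reaction with Ph3P=CHCO2Me gives methyl (2E,4Z,6R,8S,10S)-6-[(tert-butyldimethylsilyl)peroxy]-4,6,10-triethyl-8-methyltetradeca-2,4-dienoate F4.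
- Bu4NF removes the silyl group and the peroxide anion adds to C3 of the dienoate. This gives methyl [(3R,6R)-4,6-diethyl-6-[(2S,4S)-4-ethyl-2-methyloctyl]-3,6-dihydro-1,2-dioxin-3-yl]acetate F5 together with its C3 epimer, methyl [(3S,6R)-4,6-diethyl-6-[(2S,4S)-4-ethyl-2-methyloctyl]-3,6-dihydro-1,2-dioxin-3-yl]acetate F6, which must be separated.
- LiOH in aqueous THF converts F5 into 31.
- This fallback gives up control at C3 in exchange for a closure that needs no leaving group.

**Step 20.** The likeliest failure is opening of the ring by β-elimination of the peroxide from the β-peroxy aldehyde under the buffered cleavage conditions or during isolation; competing oxidation of the ring alkene is a lesser risk. Fallback, from 27 and back at 31, in which C1 is carried as a protected alcohol through the ring closure and the aldehyde is never isolated: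
- Lemieux–Johnson cleavage of 27 gives (3S,4Z,6R,8S,10S)-6-[(tert-butyldimethylsilyl)peroxy]-4,6,10-triethyl-3-hydroxy-8-methyltetradec-4-enal F7.
- NaBH4 gives (3S,4Z,6R,8S,10S)-6-[(tert-butyldimethylsilyl)peroxy]-4,6,10-triethyl-8-methyltetradec-4-ene-1,3-diol F8.
- t-BuMe2SiCl/imidazole gives (3S,4Z,6R,8S,10S)-1-[(tert-butyldimethylsilyl)oxy]-6-[(tert-butyldimethylsilyl)peroxy]-4,6,10-triethyl-8-methyltetradec-4-en-3-ol F9.
- Ms2O/i-Pr2NEt gives (3S,4Z,6R,8S,10S)-1-[(tert-butyldimethylsilyl)oxy]-6-[(tert-butyldimethylsilyl)peroxy]-4,6,10-triethyl-8-methyltetradec-4-en-3-yl methanesulfonate F10, which is not isolated.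
- Excess Bu4NF closes the ring and frees the primary alcohol, giving 2-[(3R,6R)-4,6-diethyl-6-[(2S,4S)-4-ethyl-2-methyloctyl]-3,6-dihydro-1,2-dioxin-3-yl]ethanol F11.
- TEMPO/NaClO2 with catalytic NaOCl in a pH 6.7 buffer oxidises F11 to 31.

## Further compounds

F0 | step 2 | none | none
F1 | step 12 | (2S,3S)-2-ethyl-2-[(2S,4S)-4-ethyl-2-methyloctyl]-3-{[(4-methoxyphenyl)methoxy]methyl}oxirane | CCCC[C@H](CC)C[C@H](C)C[C@]1(CC)O[C@H]1COCc1ccc(OC)cc1
F2 | step 12 | (2S,3R,5S,7S)-3,7-diethyl-3-hydroperoxy-1-[(4-methoxyphenyl)methoxy]-5-methylundecan-2-ol | CCCC[C@H](CC)C[C@H](C)C[C@](OO)(CC)[C@@H](O)COCc1ccc(OC)cc1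
F3 | step 12 | (2S,3R,5S,7S)-3-[(tert-butyldimethylsilyl)peroxy]-3,7-diethyl-1-[(4-methoxyphenyl)methoxy]-5-methylundecan-2-ol | CCCC[C@H](CC)C[C@H](C)C[C@](OO[Si](C)(C)C(C)(C)C)(CC)[C@@H](O)COCc1ccc(OC)cc1
F4 | step 19 | methyl (2E,4Z,6R,8S,10S)-6-[(tert-butyldimethylsilyl)peroxy]-4,6,10-triethyl-8-methyltetradeca-2,4-dienoate | CCCC[C@H](CC)C[C@H](C)C[C@](OO[Si](C)(C)C(C)(C)C)(CC)/C=C(CC)\C=C\C(=O)OC
F5 | step 19 | methyl [(3R,6R)-4,6-diethyl-6-[(2S,4S)-4-ethyl-2-methyloctyl]-3,6-dihydro-1,2-dioxin-3-yl]acetate | CCCC[C@H](CC)C[C@H](C)C[C@]1(CC)C=C(CC)[C@@H](CC(=O)OC)OO1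
F6 | step 19 | methyl [(3S,6R)-4,6-diethyl-6-[(2S,4S)-4-ethyl-2-methyloctyl]-3,6-dihydro-1,2-dioxin-3-yl]acetate | CCCC[C@H](CC)C[C@H](C)C[C@]1(CC)C=C(CC)[C@H](CC(=O)OC)OO1
F7 | step 20 | (3S,4Z,6R,8S,10S)-6-[(tert-butyldimethylsilyl)peroxy]-4,6,10-triethyl-3-hydroxy-8-methyltetradec-4-enal | CCCC[C@H](CC)C[C@H](C)C[C@](OO[Si](C)(C)C(C)(C)C)(CC)/C=C(CC)\[C@@H](O)CC=O
F8 | step 20 | (3S,4Z,6R,8S,10S)-6-[(tert-butyldimethylsilyl)peroxy]-4,6,10-triethyl-8-methyltetradec-4-ene-1,3-diol | CCCC[C@H](CC)C[C@H](C)C[C@](OO[Si](C)(C)C(C)(C)C)(CC)/C=C(CC)\[C@@H](O)CCO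
F9 | step 20 | (3S,4Z,6R,8S,10S)-1-[(tert-butyldimethylsilyl)oxy]-6-[(tert-butyldimethylsilyl)peroxy]-4,6,10-triethyl-8-methyltetradec-4-en-3-ol | CCCC[C@H](CC)C[C@H](C)C[C@](OO[Si](C)(C)C(C)(C)C)(CC)/C=C(CC)\[C@@H](O)CCO[Si](C)(C)C(C)(C)C
F10 | step 20 | (3S,4Z,6R,8S,10S)-1-[(tert-butyldimethylsilyl)oxy]-6-[(tert-butyldimethylsilyl)peroxy]-4,6,10-triethyl-8-methyltetradec-4-en-3-yl methanesulfonate | CCCC[C@H](CC)C[C@H](C)C[C@](OO[Si](C)(C)C(C)(C)C)(CC)/C=C(CC)\[C@@H](OS(C)(=O)=O)CCO[Si](C)(C)C(C)(C)C
F11 | step 20 | 2-[(3R,6R)-4,6-diethyl-6-[(2S,4S)-4-ethyl-2-methyloctyl]-3,6-dihydro-1,2-dioxin-3-yl]ethanol | CCCC[C@H](CC)C[C@H](C)C[C@]1(CC)C=C(CC)[C@@H](CCO)OO1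
A1 | alternative 1 | methyl (2E,4Z,6R,8S,10S)-4,6,10-triethyl-6-hydroperoxy-8-methyltetradeca-2,4-dienoate | CCCC[C@H](CC)C[C@H](C)C[C@](OO)(CC)/C=C(CC)\C=C\C(=O)OC
A2 | alternative 1 | methyl [(3R,6R)-4,6-diethyl-6-[(2S,4S)-4-ethyl-2-methyloctyl]-3,6-dihydro-1,2-dioxin-3-yl]acetate | CCCC[C@H](CC)C[C@H](C)C[C@]1(CC)C=C(CC)[C@@H](CC(=O)OC)OO1
A3 | alternative 2 | [(2S,3S)-3-ethyl-3-[(2S,4S)-4-ethyl-2-methyloctyl]oxiran-2-yl]methanol | CCCC[C@H](CC)C[C@H](C)C[C@]1(CC)O[C@H]1CO
A4 | alternative 2 | (2S,3R,5S,7S)-3,7-diethyl-3-hydroperoxy-5-methylundecane-1,2-diol | CCCC[C@H](CC)C[C@H](C)C[C@](OO)(CC)[C@@H](O)CO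
A5 | alternative 3 | (2E,4E)-5-ethyl-3-methylnona-2,4-dien-1-ol | CCCC/C(CC)=C/C(C)=C/CO
A6 | alternative 3 | (3S,5S)-5-ethyl-3-methylnonan-1-ol | CCCC[C@H](CC)C[C@H](C)CCO
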